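## The problem

(+)-Methylphelligrin A 6 is a flavanone: the trioxygenated ring A is fused to the dihydropyranone ring C, which carries the 4-hydroxyphenyl ring B at C2. Beyond this skeleton it has one extra carbon–carbon bond, the diarylmethane link from C6 of ring A to the CH2 of a 2-hydroxybenzyl group. C6 lies between the chelated 5-OH and the 7-OMe, while the equally activated C8 stays free. The only stereocentre is C2, with R configuration, opposite to the (2S) series of the citrus flavanones; nothing in the molecule can relay it, so it must come from a resolution or an enantioselective bond formation. C2 is also the fragile point: base, and the 4'-phenoxide in particular, opens ring C to the 2'-hydroxychalcone, and reclosure racemises C2; because the opened form has two free ortho hydroxyls, reclosure can also move a C6 substituent to C8. One of four phenolic oxygens must end as a methyl ether, and the free phenols, the benzylic C2–O1 bond and the aryl ketone exclude strong base, hot hard Lewis acids and forcing hydrogenation late in the route. A short synthesis is possible because C6 is an electron-rich C–H carbon (ortho to 5-OH and 7-OMe, para to O1) and its substituent is exactly what forms when such a carbon captures an ortho-quinone methide; the neighbouring 5-OH, chelated to the C4 carbonyl, is a handle for steering the electrophile to C6.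

## Retrosynthesis

**6 to 3 and 4.** The C6–CH2 bond is cut. Other cuts near C6, or any cut through ring C, would require a prefunctionalised ring A and protecting groups. This cut leaves the complete flavanone (R)-sakuranetin 3 and the commodity alcohol 2-hydroxybenzyl alcohol 4, which loses water in the flask to give ortho-quinone methide 5. Seven carbons and one phenol are removed at once and no oxygen needs protection. The forward reaction must attack C6 and not C8, stop after one benzylation, leave ring B and the phenolic oxygens alone, and run in a non-basic medium so that C2 keeps its configuration.

**3 to 2.** No skeletal bond is cut; the stereochemical problem is separated from the constitutional one, and 3 is taken from racemic sakuranetin 2 by chromatography on a chiral phase. Resolving here means that only the correct enantiomer consumes 4 and that the final purification is only a regioisomer separation. An enantioselective construction of C2 would need a new flavanone synthesis with the protecting groups this plan avoids. The antipode of 3 is not lost, since base racemises it through the chalcone and it can be resolved again. The forward operation must give full separation at preparative load and must not racemise the product during recovery.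

**2 to 1.** The O7–CH3 bond is cut. Racemic naringenin 1 is commercial and contains every carbon of the flavanone. Its three hydroxyls differ in acidity: the 7-OH is a vinylogous acid, para to the carbonyl; the 5-OH is held in the chelate; the 4'-OH is an ordinary phenol. The forward reaction is a single O-methylation with one equivalent of weak base and methylating agent; ring opening by the base is harmless at the racemic stage.

## Roads not taken

**Alternative 1:** The cut is the aryl ether bond O1–C8a of ring C. In the forward direction the hydroxyl at the future C2 of the bromoaryl 1,3-diol A2 would be joined to the brominated ring carbon by CuI, 3,4,7,8-tetramethyl-1,10-phenanthroline and Cs2CO3 (intramolecular Ullmann-type etherification), closing ring C as flavan-4-ol A1.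
- Merits: the benzyl group is on the arene before ring C exists, so the C6/C8 question does not arise. C2 comes from established asymmetric carbonyl chemistry on an open chain. Closing at the alcohol oxidation level keeps the retro-oxa-Michael pathway shut during ring formation.
- Weak points: A2 is a pentasubstituted bromoarene with a diarylmethane and a stereodefined diol, and would need many steps. Its aryl bromide is electron-rich and flanked by the side chain, a slow case for CuI-mediated etherification. After closure, three operations remain: oxidation at C4, selective cleavage of the 5-O-methyl ether, and hydrogenolysis of two benzyl ethers without breaking the benzylic C2–O1 bond.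
- Comparison: this road is better in regiochemical certainty and in how the stereocentre is made. The chosen plan sets against it three steps instead of well over ten, no protecting groups, and a selectivity problem handled by a separation.

**Alternative 2:** The cut is the C2–C1' bond between ring C and ring B. Forward, Pd(OCOCF3)2 with a chiral tert-butyl pyridine–oxazoline ligand would add 4-(benzyloxy)phenylboronic acid A5 to C2 of chromone A4 (asymmetric conjugate addition of an arylpalladium species), giving flavanone A3 with C2 set by the ligand.
- Merits: the stereocentre is made catalytically with no discarded enantiomer. The benzyl position is fixed in A4. The step is convergent.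
- Weak points: A4 has a 5-methoxy group peri to the carbonyl and two more donor oxygens on ring A, which make the enone a poor and crowded acceptor; protodeboronation of the electron-rich A5 then competes. After the key step, selective 5-O-demethylation and double debenzylation remain. A4 itself needs a multistep preparation in which the benzyl group goes onto a symmetrical phloroglucinol-derived arene before the pyranone is built.
- Comparison: in how C2 is made and in regiochemical certainty this road is clearly better. The chosen plan offers in return its brevity, two commodity starting materials, no protecting groups, and recycling of the unwanted enantiomer by racemisation. On a larger scale, where discarding or recycling half of 2 weighs more, alternative 2 would deserve a second look.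

**Alternative 3:** The cuts are C5–C6, C7–C8 and C4a–C5; ring A is assembled last. Forward, irradiation of diazoketone A7 triggers a Wolff rearrangement to a vinylketene, which adds ynol ether A8 in a [2+2] cycloaddition. Four-electron electrocyclic opening of the cyclobutenone and six-electron closure of the dienylketene give, after tautomerisation, phenol A6 (a Danheiser-type benzannulation).
- Merits: the polarisation of A8 places the methoxy carbon at C7 and the benzyl-bearing carbon at C6, so the ring A pattern is unambiguous. The 5-OH emerges free and the 7-OMe is in place, so no selective demethylation is needed. C2 is carried in from a pyranone made beforehand.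
- Weak points: A7 is a cross-conjugated, light-absorbing β-alkoxy enone whose C2–O bond can open like that of a flavanone. A8 is an acid-sensitive ynol ether. Both need several steps, and two debenzylations still follow.
- Comparison: the regiocontrol is better than in the chosen plan, and nothing has to be separated from a C8 isomer. The chosen plan sets against this a far shorter route with robust, commercial inputs and no photochemistry on a sensitive diazo compound.

Key step: step 3

Assumption: the synthetic, racemic grade of naringenin is used, and the dextrorotatory sign of 6 is taken to belong to the 2R configuration of the structure.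

## Route

Step 1
Reactants: 1 (±)-naringenin
Product: 2 (±)-sakuranetin (rac-5-hydroxy-2-(4-hydroxyphenyl)-7-methoxychroman-4-one)
Conditions: Me2SO4 (1.0 equiv), K2CO3 (1.0 equiv), acetone, 25 °C
Reagents that add atoms: dimethyl sulfate, COS(=O)(=O)OC
Why: Williamson-type O-methylation under acidity control: the 7-OH, para to the C4 carbonyl, is the only hydroxyl deprotonated to a useful extent by one equivalent of K2CO3, the 5-OH is tied up in the hydrogen bond to C4=O and the 4'-OH is an ordinary phenol, so one equivalent of dimethyl sulfate should end up on O7. Any opening and reclosure of ring C by the base is without consequence for a racemate.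

Step 2
Reactants: 2 (±)-sakuranetin
Product: 3 (R)-sakuranetin ((2R)-5-hydroxy-2-(4-hydroxyphenyl)-7-methoxychroman-4-one)
Conditions: preparative HPLC, amylose tris(3,5-dimethylphenylcarbamate) on silica, n-hexane/EtOH with a trace of AcOH, 20 °C; fractions concentrated below 30 °C
Reagents that add atoms: none
Why: Enantiomer separation on a chiral stationary phase (chromatographic resolution); polysaccharide carbamate phases are the standard means of resolving hydroxylated flavanones, and no bond is made or broken. The C2 stereocentre of the route is fixed here by selecting the (R)-enantiomer, to be recognised by a circular dichroism sign pattern that should mirror that of the natural (2S)-flavanones; the slightly acidic eluent and cold evaporation keep the chalcone pathway closed.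

Step 3
Reactants: 3 (R)-sakuranetin; 4 2-hydroxybenzyl alcohol
Product: 6 (+)-methylphelligrin A ((2R)-5-hydroxy-6-(2-hydroxybenzyl)-2-(4-hydroxyphenyl)-7-methoxychroman-4-one), via ortho-quinone methide 5 (not isolated)
Conditions: ZnCl2 (anhydrous, 2 equiv), 1,4-dioxane, 80 °C; 4 (1.1 equiv) added in portions
Reagents that add atoms: none
Why: ZnCl2 binds the phenol and the benzylic hydroxyl of 4, ionises the C–O bond and expels water to give ortho-quinone methide 5 (or its ZnCl2-bound zwitterionic equivalent), whose exocyclic CH2 is a soft carbon electrophile. C6 of ring A in 3, ortho to the 5-OH and the 7-OMe and para to O1, adds to that CH2 in a conjugate sense, and proton loss from the resulting cyclohexadienone restores both aromatic rings with the C6–CH2 bond in place. The closest known reaction type is the ZnCl2-mediated Friedel–Crafts C-benzylation of 5,7-dioxygenated flavanones and dihydrochalcones with 2-hydroxybenzyl alcohol. No ring is closed and no stereocentre is created; C2 is a spectator, and the non-basic medium denies it the phenoxide- or enolate-driven retro-oxa-Michael opening that racemises flavanones. The step needs C6 over C8, one benzylation and not two, and ring A over ring B and over the phenolic oxygens. ZnCl2 bound in the chelate of O5 and the C4 carbonyl can also bind the oxygen of 5, which places the methylene next to C6 and away from C8; the mono-phenolic ring B is far less nucleophilic than ring A, and O-alkylation is reversible under the Lewis acid. Adding 4 in portions and stopping short of full conversion should hold back a second benzylation, and material from attack at C8 is removed by chromatography.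

## Compound list

1 | (±)-naringenin (rac-5,7-dihydroxy-2-(4-hydroxyphenyl)chroman-4-one) | O=C1CC(c2ccc(O)cc2)Oc2cc(O)cc(O)c12 | starting material
2 | (±)-sakuranetin (rac-5-hydroxy-2-(4-hydroxyphenyl)-7-methoxychroman-4-one) | COc1cc2c(c(O)c1)C(=O)CC(c1ccc(O)cc1)O2 | intermediate
3 | (R)-sakuranetin ((2R)-5-hydroxy-2-(4-hydroxyphenyl)-7-methoxychroman-4-one) | COc1cc2c(c(O)c1)C(=O)C[C@H](c1ccc(O)cc1)O2 | intermediate
4 | 2-hydroxybenzyl alcohol (2-(hydroxymethyl)phenol) | OCc1ccccc1O | starting material
5 | ortho-quinone methide (6-methylidenecyclohexa-2,4-dien-1-one) | C=C1C=CC=CC1=O | intermediate
6 | (+)-methylphelligrin A ((2R)-5-hydroxy-6-(2-hydroxybenzyl)-2-(4-hydroxyphenyl)-7-methoxychroman-4-one) | COc1cc2c(c(O)c1Cc1ccccc1O)C(=O)C[C@H](c1ccc(O)cc1)O2 | target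

## Step count and risks

Total step count: 3. Longest linear sequence: 3 steps (1 to 2 to 3 to 6); compound 4 enters in step 3.

**Step 3 (key step).** The most likely failure is poor site selectivity: attack at C8 competing with attack at C6, followed by a second benzylation. C8 is activated by the same three oxygens and is less crowded, and the ZnCl2 chelate is the only element favouring C6. The fallback replaces the Friedel–Crafts step by a cross-coupling whose site is fixed by a halogen; it sets out from 3 and returns at 6. Benzyltrimethylammonium dichloroiodate (1 equiv) with CaCO3 in CH2Cl2/MeOH at 20 °C, a reagent that iodinates 5-hydroxy-7-alkoxy flavonoids ortho to the chelated hydroxyl, should give the aryl iodide (R)-6-iodosakuranetin F1. The coupling partner is the benzylzinc reagent [2-(benzyloxy)benzyl]zinc chloride F2, prepared beforehand from the corresponding benzyl chloride by LiCl-assisted zinc insertion. Negishi coupling of F1 with F2, added slowly under Pd(OAc)2/SPhos in THF at 25 °C so that the free phenols are tolerated, should give the benzyl ether (R)-6-[2-(benzyloxy)benzyl]sakuranetin F3. Hydrogenolysis of the benzyl ether of F3 (H2, Pd/C, EtOAc, 20 °C) then gives 6. The detour stays neutral to weakly acidic, so C2 is not endangered. If slow erosion of configuration at C2 under the warm Lewis acid proves to be the limiting process instead, the racemate-first path described under step 2 applies.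

**Step 2.** The most likely failure is insufficient throughput: overlap of the enantiomer bands at preparative load and poor solubility of the phenolic flavanone in the hexane-rich eluent. Partial racemisation during concentration of the alcoholic fractions, by reversible opening to the chalcone assisted by the 4'-OH, is also possible. The fallback moves the resolution to the end, so that resolved material never faces a further reaction; it sets out from 2 and returns at 6. Compounds 2 and 4 under the conditions of step 3 should give racemic methylphelligrin A F4, which is then separated on the same kind of polysaccharide phase into 6 and its antipode. The extra hydroxyaryl group adds interaction sites for the carbamate phase, and F4 also serves as the racemic reference for checking the enantiomeric purity of 6 from the main route.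

**Step 1.** The most likely failure is over-methylation at the 4'-oxygen, and methylation of ring-opened material, when the phenoxide concentration is not controlled; the acidity gap between 7-OH and 4'-OH is only moderate. The fallback differentiates the hydroxyls by protecting groups instead of acidity; it sets out from 1 and returns at 2. Peracetylation (Ac2O, pyridine, 20 °C) should give (±)-naringenin triacetate F5. The 7-acetate of F5, the most electrophilic because it sits para to the carbonyl, is removed selectively with PhSH and imidazole in NMP at 0 °C to give the 7-phenol (±)-5,4'-di-O-acetylnaringenin F6. Mitsunobu methylation of the free 7-OH of F6 (MeOH, PPh3, DIAD, THF, 0 to 20 °C) should give the methyl ether (±)-5,4'-di-O-acetylsakuranetin F7. Acidic methanolysis of F7 (HCl, MeOH, 40 °C) removes both acetates and returns 2.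

## Further compounds

F1 | step 3 | (R)-6-iodosakuranetin ((2R)-5-hydroxy-2-(4-hydroxyphenyl)-6-iodo-7-methoxychroman-4-one) | COc1cc2c(c(O)c1I)C(=O)C[C@H](c1ccc(O)cc1)O2
F2 | step 3 | [2-(benzyloxy)benzyl]zinc chloride | Cl[Zn]Cc1ccccc1OCc1ccccc1
F3 | step 3 | (R)-6-[2-(benzyloxy)benzyl]sakuranetin ((2R)-6-[2-(benzyloxy)benzyl]-5-hydroxy-2-(4-hydroxyphenyl)-7-methoxychroman-4-one) | COc1cc2c(c(O)c1Cc1ccccc1OCc1ccccc1)C(=O)C[C@H](c1ccc(O)cc1)O2
F4 | step 2 | (±)-methylphelligrin A (rac-5-hydroxy-6-(2-hydroxybenzyl)-2-(4-hydroxyphenyl)-7-methoxychroman-4-one) | COc1cc2c(c(O)c1Cc1ccccc1O)C(=O)CC(c1ccc(O)cc1)O2
F5 | step 1 | (±)-naringenin triacetate (rac-2-(4-acetoxyphenyl)-4-oxochroman-5,7-diyl diacetate) | CC(=O)Oc1ccc(cc1)C1CC(=O)c2c(OC(C)=O)cc(OC(C)=O)cc2O1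
F6 | step 1 | (±)-5,4'-di-O-acetylnaringenin (rac-2-(4-acetoxyphenyl)-7-hydroxy-4-oxochroman-5-yl acetate) | CC(=O)Oc1ccc(cc1)C1CC(=O)c2c(OC(C)=O)cc(O)cc2O1
F7 | step 1 | (±)-5,4'-di-O-acetylsakuranetin (rac-2-(4-acetoxyphenyl)-7-methoxy-4-oxochroman-5-yl acetate) | CC(=O)Oc1ccc(cc1)C1CC(=O)c2c(OC(C)=O)cc(OC)cc2O1
A1 | alternative 1 | (2R,4S)-6-[2-(benzyloxy)benzyl]-2-[4-(benzyloxy)phenyl]-5,7-dimethoxychroman-4-ol | COc1cc2c(c(OC)c1Cc1ccccc1OCc1ccccc1)[C@@H](O)C[C@H](c1ccc(OCc3ccccc3)cc1)O2
A2 | alternative 1 | (1S,3R)-1-{3-[2-(benzyloxy)benzyl]-6-bromo-2,4-dimethoxyphenyl}-3-[4-(benzyloxy)phenyl]propane-1,3-diol | COc1cc(Br)c(c(OC)c1Cc1ccccc1OCc1ccccc1)[C@@H](O)C[C@@H](O)c1ccc(OCc2ccccc2)cc1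
A3 | alternative 2 | (R)-6-[2-(benzyloxy)benzyl]-2-[4-(benzyloxy)phenyl]-5,7-dimethoxychroman-4-one | COc1cc2c(c(OC)c1Cc1ccccc1OCc1ccccc1)C(=O)C[C@H](c1ccc(OCc3ccccc3)cc1)O2
A4 | alternative 2 | 6-[2-(benzyloxy)benzyl]-5,7-dimethoxy-4H-chromen-4-one | COc1cc2occc(=O)c2c(OC)c1Cc1ccccc1OCc1ccccc1
A5 | alternative 2 | 4-(benzyloxy)phenylboronic acid | OB(O)c1ccc(OCc2ccccc2)cc1
A6 | alternative 3 | (R)-6-[2-(benzyloxy)benzyl]-2-[4-(benzyloxy)phenyl]-5-hydroxy-7-methoxychroman-4-one | COc1cc2c(c(O)c1Cc1ccccc1OCc1ccccc1)C(=O)C[C@H](c1ccc(OCc3ccccc3)cc1)O2
A7 | alternative 3 | (R)-2-[4-(benzyloxy)phenyl]-6-(2-diazoacetyl)-2,3-dihydro-4H-pyran-4-one | [N-]=[N+]=CC(=O)C1=CC(=O)C[C@H](c2ccc(OCc3ccccc3)cc2)O1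
A8 | alternative 3 | 1-(benzyloxy)-2-(3-methoxyprop-2-yn-1-yl)benzene | COC#CCc1ccccc1OCc1ccccc1
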